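## Structural features

The target is a chalcone. A 4-hydroxyphenyl ketone (ring A) is joined through an E-configured enone to C5 of a 2,3-dihydro-1-benzofuran, made of benzene ring B fused to dihydrofuran ring C. Ring B carries four contiguous substituents: O1 on C7a, C3 on C3a, the methoxy group on C4 and the enone on C5, so O1 is para and the methoxy group ortho to the enone carbon. The only stereocentre is C2 of ring C, S-configured, flanked by O1, the C3 methylene and a non-stereogenic tertiary carbinol carbon. It has no stereogenic neighbour and no nearby group that could relay chirality, but it is also not epimerisable. The fragile parts are the enone (a Michael acceptor, best made last), the free phenol, and the tertiary alcohol beside the ring oxygen, which strong acid dehydrates or ring-expands to a chromanol. The real difficulty is twofold: the regiodefined 1,2,3,4-substitution of ring B, and an isolated stereocentre at C2 that must be set by a reagent. The key step exploits the C3a–C7a bond: with the methoxy group on C4 these two carbons form a 3-methoxybenzyne pattern, which sends an oxygen nucleophile to C7a and carbon to C3a. O1, C3 and C2 of ring C can therefore be grafted on in one operation, with C2 at the carboxylate oxidation level on a flat furan that is hydrogenated asymmetrically afterwards.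

## Logic of the disconnections

**24 to 21 and 22.** The enone Cα=Cβ bond is cut. It is the only bond joining the two aromatic halves, and an aldol condensation forms it with the E geometry under thermodynamic control. Ring A then comes from a commercial ketone and all the complexity sits in one chiral aldehyde. The forward step must tolerate a free phenol and a tertiary alcohol under base.

**21 to 20.** The aldehyde is traced back to its cyclic acetal. The C5 carbon must stay masked through organolithium, ylide, Grignard and hydrogenation chemistry. The unmasking must be mild enough to spare the tertiary alcohol.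

**20 to 19.** The C2–H and C3–H bonds are removed, which erases the only stereocentre and leaves a flat benzofuran. The forward step needs a catalyst that reduces the furan C2=C3 bond, not the benzene ring, and that distinguishes the two faces at C2.

**19 to 17.** The two C–CH3 bonds of the carbinol are cut, leading back to an ester on C2. The addition is placed on the flat benzofuran because an α-aryloxy ester stereocentre would be epimerisable under the basic conditions.

**17 to 9, 10 and 11.** Four bonds are cut: C7a–O1, C3a–C3, C3–C2 and O1–C2. This removes the whole furan ring and leaves an aryne precursor, a one-carbon/one-oxygen donor and a two-carbon donor with a leaving group. The gain is the largest of the route: one ring and four skeletal bonds in one flask. The demand is regiocontrol in the addition to an unsymmetrical aryne.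

**9 to 7 (through 8).** The O–S bond of the triflate is cut and the phenol is traced back to its carbamate. The forward step must free the phenol without attacking the adjacent aryl–silicon bond or the acetal.

**7 to 3.** The aryl–silicon bond is cut at the carbon lying between the two oxygen substituents. That site is the most acidic ring position once the carbamate is in place. The forward step needs a directing group that survives butyllithium and a silylation protocol that leaves the acetal intact.

**3 to 2 to 1.** The acetal C–O bonds and the carbamate O–C bond are cut, leading to a commercial hydroxy aldehyde that already holds the C4 methoxy group, the C5 carbon and the C7a oxygen in the right relationship.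

## Other disconnections considered

**Alternative 1:** The cut runs through C3–C3a and O1–C2 of a partly saturated bicycle. Cyclohexane-1,3-dione A1 and the (Z)-butenediyl biscarbonate A2 would be joined under Pd2(dba)3 (a zerovalent palladium source) and a chiral DACH-phenyl bisphosphine. A π-allyl complex is C-allylated by the dione; a second ionisation and enol O-allylation close the dihydrofuran and set C2, giving vinyl enone A3.

- In its favour: the stereocentre arises in the ring-forming event itself, from two commodity chemicals, at ambient pressure. On this point the alternative is the better of the two.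
- Against it here: ring B does not yet exist. A3 must be dehydrogenated to phenol A4 without harming the vinyl group or re-ionising the allylic ether stereocentre. The C5 carbon must then be added by ortho-formylation and the phenol methylated. The vinyl group must become the dimethyl carbinol by Wacker oxidation and methyl addition, and allylic ethers are poor substrates for Markovnikov-selective Wacker oxidation.
- Comparison: the chosen plan has the C4 and C5 substituents in place from compound 1, whereas the alternative installs them late by phenol-directed chemistry. Both rely on catalyst-controlled enantioselection, and the alternative's is the better precedented for its own substrate. In step count the alternative is roughly equal to the nine steps proposed here, or one step shorter if aromatisation takes a single operation.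

**Alternative 2:** The cut is the C2–C3 bond. Tosylhydrazone A5, with Cs2CO3 and Co(Por*), the divalent cobalt complex of a chiral D2-symmetric amidoporphyrin, would give a diazo compound in situ. Loss of N2 gives a cobalt-bound benzylic carbon radical at C3. 1,5-Hydrogen transfer from the O–CH2 group moves the radical to C2, and radical substitution closes the ring to bromide A6 with catalyst control at C2.

- In its favour: ring closure and stereocentre in one mild step without pressure equipment, and a C5 bromide ready for formylation. Setting the stereocentre during ring formation makes the alternative equal or better on that point.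
- Against it here: the carbene carbon sits between two ortho oxygen substituents, and the C4 methoxy group offers three C–H bonds in the same 1,5-relationship, so hydrogen transfer from the wrong side is a real competitor. The wanted C–H bond is next to a fully substituted silyloxy carbon and is hindered. The ligand needs its own multistep synthesis.
- Comparison: both plans carry a C5 handle, but the alternative's needs halogen–metal exchange, formylation and silyl removal afterwards. Site selectivity in a radical hydrogen transfer is less securely controlled by this substrate than the polarity of a 3-methoxybenzyne. In step count the alternative is about equal, roughly eight steps.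

**Alternative 3:** The cut removes ring B altogether: C7a–C3a, C4–C5 and formally CO2. Heating pyrone A7, whose C3 oxygen carries an S-configured tether ending in a 1-methoxyalkyne, would give an intramolecular Diels–Alder addition of the pyrone diene to the alkyne. The bridged lactone then loses CO2 to give ester A8, with ring C closed by the same cycloaddition.

- In its favour: the C4 methoxy and C5 ester positions are fixed by construction, with no regiochemical question at all, which is better than the chosen plan. The stereocentre comes from the tether and is never at risk. No catalyst is needed, and the electron-poor pyrone ester is well matched to the electron-rich alkyne.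
- Against it here: A7 requires a stereodefined secondary alcohol flanked by a tertiary carbinol to be etherified with a 3-hydroxypyrone, a hindered substitution. It also carries an acid-sensitive ynol ether through several steps and a high-temperature key step.
- Comparison: regiocontrol and reliability of enantiopurity are equal or better than in the chosen plan. Step economy is clearly worse (probably twelve or more steps), and the precursor is far more fragile than silyl triflate 9.

Key step: step 5

**Remarks on the chemistry (assumptions and design choices)**

- Regiochemical bookkeeping: in 1 the carbons bearing CHO, OMe, H and OH become C5, C4, C3a and C7a of the benzofuran. Silicon on C3a, triflate on C7a and oxygen attack at C7a reproduce the target pattern (O1 para, OMe ortho to the C5 carbon). The target descriptor at C2 is S.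
- Assumption: the (R,R)-configured carbene ligand is taken to deliver H2 to the Re face of C2 of 19 (priorities O1 > CMe2OH > C3). This is the same topological face that leads to R-configured 2-alkyl dihydrobenzofurans; the oxygen-bearing substituent changes the descriptor to S. If the facial sense proves opposite, the (S,S)-ligand is used.
- Precursor design: an N-isopropyl carbamate is used because it can be removed from the hindered ortho-silyl phenol with amines alone. The carbamate is installed before the acetal because acetals of para-hydroxybenzaldehydes are very acid-labile. Anhydrous CsF replaces hydrated fluoride so that intermediate 14 is not hydrolysed.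
- Compounds 1, 10, 11 and 22 are treated as commercial.

## Route

Step 1
Reactants: 1 4-hydroxy-2-methoxybenzaldehyde
Product: 2 4-formyl-3-methoxyphenyl propan-2-ylcarbamate
Conditions: i-PrNCO, Et3N (cat.), CH2Cl2, 25 °C
Reagents that add atoms: isopropyl isocyanate, CC(C)N=C=O
Why: Base-catalysed addition of the phenol to the isocyanate (O-carbamoylation) leaves the aldehyde untouched; the N-monoalkyl carbamate becomes a strong ortho-directing group once N-silylated and is later removed under mild amine conditions through an isocyanate, and acylating the para-oxygen makes the aldehyde electrophilic enough for clean acetalisation.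

Step 2
Reactants: 2 4-formyl-3-methoxyphenyl propan-2-ylcarbamate
Product: 3 4-(1,3-dioxolan-2-yl)-3-methoxyphenyl propan-2-ylcarbamate
Conditions: HOCH2CH2OH, HC(OEt)3, p-TsOH·H2O (cat.), CH2Cl2, 25 °C; Et3N quench
Reagents that add atoms: ethane-1,2-diol, OCCO
Why: Acid-catalysed acetalisation with the orthoester as water scavenger at room temperature, which the aryl carbamate tolerates; the dioxolane masks the aldehyde against the organolithium, the ylide and the Grignard reagent to come.

Step 3
Reactants: 3 4-(1,3-dioxolan-2-yl)-3-methoxyphenyl propan-2-ylcarbamate
Product: 7 4-(1,3-dioxolan-2-yl)-3-methoxy-2-(trimethylsilyl)phenyl propan-2-ylcarbamate, via N-silyl carbamate 4 (not isolated), via aryllithium 5 (not isolated), via N-silyl arylsilane 6 (not isolated)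
Conditions: TBSOTf (1.0 equiv), TMEDA, Et2O, 0 → 25 °C; n-BuLi, TMEDA, −78 °C; TMSCl, −78 → 25 °C; aq. NaH2PO4 work-up
Reagents that add atoms: chlorotrimethylsilane, C[Si](C)(C)Cl
Why: Directed ortho-metalation: in situ N-silylation blocks the N–H and prevents loss of isocyanate, butyllithium–TMEDA then removes the ring proton flanked by the carbamate and the methoxy group (the site activated by both oxygen directors) and TMSCl silylates the aryllithium 5; the single equivalent of silyl triflate is consumed by the N–H faster than it can open the acetal, and the weakly acidic phosphate work-up cleaves the labile N–Si bond of 6 without hydrolysing the dioxolane.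

Step 4
Reactants: 7 4-(1,3-dioxolan-2-yl)-3-methoxy-2-(trimethylsilyl)phenyl propan-2-ylcarbamate
Product: 9 4-(1,3-dioxolan-2-yl)-3-methoxy-2-(trimethylsilyl)phenyl trifluoromethanesulfonate, via phenol 8 (not isolated)
Conditions: DBU, Et2NH, MeCN, 40 °C; then PhNTf2, 25 °C
Reagents that add atoms: N-phenylbis(trifluoromethanesulfonimide), O=S(=O)(N(c1ccccc1)S(=O)(=O)C(F)(F)F)C(F)(F)F
Why: DBU induces E1cB loss of isopropyl isocyanate from the N–H carbamate, diethylamine traps it as a urea, and the ortho-silyl phenoxide of 8 is sulfonylated in the same flask (one-pot decarbamoylation–triflation of ortho-silyl aryl carbamates); no hydride or strong nucleophile is used, so the aryl–silicon bond and the acetal are not endangered.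

Step 5
Reactants: 9 4-(1,3-dioxolan-2-yl)-3-methoxy-2-(trimethylsilyl)phenyl trifluoromethanesulfonate; 10 N,N-dimethylformamide; 11 ethyl (dimethyl-λ4-sulfanylidene)acetate
Product: 17 ethyl 5-(1,3-dioxolan-2-yl)-4-methoxy-1-benzofuran-2-carboxylate, via aryne 12 (not isolated), via benzoxete 13 (not isolated), via ortho-quinone methide 14 (not isolated), via sulfonium phenoxide 15 (not isolated), via 3-amino-2,3-dihydrobenzofuran 16 (not isolated)
Conditions: CsF (3 equiv), 11 (2 equiv, slow addition), anhydrous DMF (solvent), 4 Å MS, 25 °C, then 60 °C
Reagents that add atoms: none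
Why: Fluoride attacks the silicon of 9 and triflate leaves, giving aryne 12; the carbonyl oxygen of 10, present as solvent, adds to the aryne carbon remote from the methoxy group (future C7a) and the aryl anion next to the methoxy group (future C3a) closes on the iminium carbon, so C7a–O1 and C3a–C3 form in a formal [2+2] addition to benzoxete 13. Electrocyclic opening of 13 gives the ortho-quinone methide 14, an aza-vinylogous iminium phenoxide. Ylide 11 adds through carbon to the exocyclic carbon of 14 (C3–C2) to give betaine 15, whose phenoxide displaces dimethyl sulfide from C2 in a 5-exo-tet SN2 closure (O1–C2), the only ring closed in this step and the same sequence as the formal [4+1] annulation of sulfonium ylides with ortho-quinone methides. E1cB loss of dimethylamine from 16 on warming aromatises the furan, so the two transient stereocentres of 16 vanish and no stereocentre has to be controlled. The closest known reaction type is the three-component benzofuran synthesis from arynes, formamides and carbon nucleophiles carrying an α-leaving group. The selectivity that matters is the regiochemistry of addition to the aryne, secured by the C4 methoxy group, whose σ-withdrawal distorts the aryne and stabilises negative charge on the adjacent carbon. Chemoselectivity for 10 over direct arylation of 11 or of liberated dimethylamine rests on 10 being the solvent, on slow addition of 11 and on warming only after 9 is consumed; the C5 dioxolane is inert throughout.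

Step 6
Reactants: 17 ethyl 5-(1,3-dioxolan-2-yl)-4-methoxy-1-benzofuran-2-carboxylate
Product: 19 2-[5-(1,3-dioxolan-2-yl)-4-methoxy-1-benzofuran-2-yl]propan-2-ol, via methyl ketone 18 (not isolated)
Conditions: MeMgBr (3.5 equiv), THF, 0 → 25 °C; aq. NH4Cl
Reagents that add atoms: methylmagnesium bromide, C[Mg]Br
Why: Double Grignard addition to the ester through ketone 18 gives the tertiary carbinol while the dioxolane and the benzofuran stay inert; it is done on the flat benzofuran because an α-aryloxy ester stereocentre at C2 would be epimerisable under these conditions, and the neutral work-up avoids dehydration of the furylic alcohol.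

Step 7
Reactants: 19 2-[5-(1,3-dioxolan-2-yl)-4-methoxy-1-benzofuran-2-yl]propan-2-ol
Product: 20 2-[(2S)-5-(1,3-dioxolan-2-yl)-4-methoxy-2,3-dihydro-1-benzofuran-2-yl]propan-2-ol
Conditions: Ru(cod)(2-methylallyl)2 (5 mol%), 1,3-bis[(1R)-1-(naphthalen-1-yl)ethyl]-4,5-dihydroimidazolium tetrafluoroborate (10 mol%), KOt-Bu (15 mol%), hexane, 70 °C; then 19, toluene–hexane, H2 (60 bar), 25–40 °C
Reagents that add atoms: none
Why: Asymmetric hydrogenation of a 2-substituted benzofuran with the ruthenium carbene catalyst formed from the divalent ruthenium precursor, the chiral imidazolinium salt and base; this catalyst class reduces the furan C2=C3 bond in preference to the benzene ring and adds both hydrogens to one face, and the C2-symmetric carbene differentiates the faces so that hydrogen reaches the Re face of C2, which gives the S configuration by catalyst control alone.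

Step 8
Reactants: 20 2-[(2S)-5-(1,3-dioxolan-2-yl)-4-methoxy-2,3-dihydro-1-benzofuran-2-yl]propan-2-ol
Product: 21 (2S)-2-(2-hydroxypropan-2-yl)-4-methoxy-2,3-dihydro-1-benzofuran-5-carbaldehyde
Conditions: 1 M aq. HCl, THF, 0 → 25 °C; NaHCO3 quench
Reagents that add atoms: water, O
Why: Hydrolysis of an electron-rich aryl dioxolane is fast in cold dilute acid, conditions under which the tertiary alcohol (no longer furylic) neither dehydrates nor ring-expands, and C2 carries neither an acidic hydrogen nor an ionisable leaving group.

Step 9
Reactants: 21 (2S)-2-(2-hydroxypropan-2-yl)-4-methoxy-2,3-dihydro-1-benzofuran-5-carbaldehyde; 22 1-(4-hydroxyphenyl)ethan-1-one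
Product: 24 (2E)-3-[(2S)-2-(2-hydroxypropan-2-yl)-4-methoxy-2,3-dihydro-1-benzofuran-5-yl]-1-(4-hydroxyphenyl)prop-2-en-1-one, via aldol adduct 23 (not isolated)
Conditions: KOH (50% aq., excess), EtOH, 25 → 40 °C; then 1 M HCl to pH 5–6 at 0 °C
Reagents that add atoms: none
Why: Claisen–Schmidt condensation: the enolate of 22 (present as its phenoxide in excess hydroxide) adds to the non-enolisable aldehyde 21 and aldol 23 loses water by E1cB elimination to the conjugated E-enone, the thermodynamically favoured geometry; C2 is not acidic and the tertiary alcohol is inert to base.

## Compound list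

1 | 4-hydroxy-2-methoxybenzaldehyde | COc1cc(O)ccc1C=O | starting material
2 | 4-formyl-3-methoxyphenyl propan-2-ylcarbamate | COc1cc(OC(=O)NC(C)C)ccc1C=O | intermediate
3 | 4-(1,3-dioxolan-2-yl)-3-methoxyphenyl propan-2-ylcarbamate | COc1cc(OC(=O)NC(C)C)ccc1C1OCCO1 | intermediate
4 | 4-(1,3-dioxolan-2-yl)-3-methoxyphenyl [tert-butyl(dimethyl)silyl](propan-2-yl)carbamate | COc1cc(OC(=O)N(C(C)C)[Si](C)(C)C(C)(C)C)ccc1C1OCCO1 | intermediate (not isolated)
5 | {6-[{[tert-butyl(dimethyl)silyl](propan-2-yl)carbamoyl}oxy]-3-(1,3-dioxolan-2-yl)-2-methoxyphenyl}lithium | [Li]c1c(OC)c(C2OCCO2)ccc1OC(=O)N(C(C)C)[Si](C)(C)C(C)(C)C | intermediate (not isolated)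
6 | 4-(1,3-dioxolan-2-yl)-3-methoxy-2-(trimethylsilyl)phenyl [tert-butyl(dimethyl)silyl](propan-2-yl)carbamate | COc1c(C2OCCO2)ccc(OC(=O)N(C(C)C)[Si](C)(C)C(C)(C)C)c1[Si](C)(C)C | intermediate (not isolated)
7 | 4-(1,3-dioxolan-2-yl)-3-methoxy-2-(trimethylsilyl)phenyl propan-2-ylcarbamate | COc1c(C2OCCO2)ccc(OC(=O)NC(C)C)c1[Si](C)(C)C | intermediate
8 | 4-(1,3-dioxolan-2-yl)-3-methoxy-2-(trimethylsilyl)phenol | COc1c(C2OCCO2)ccc(O)c1[Si](C)(C)C | intermediate (not isolated)
9 | 4-(1,3-dioxolan-2-yl)-3-methoxy-2-(trimethylsilyl)phenyl trifluoromethanesulfonate | COc1c(C2OCCO2)ccc(OS(=O)(=O)C(F)(F)F)c1[Si](C)(C)C | intermediate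
10 | N,N-dimethylformamide | CN(C)C=O | starting material
11 | ethyl (dimethyl-λ4-sulfanylidene)acetate | CCOC(=O)C=S(C)C | starting material
12 | 4-(1,3-dioxolan-2-yl)-3-methoxybenzyne (aryne bond between the former C–Si and C–OTf carbons) | COC1=C(C2OCCO2)C=CC#C1 | intermediate (not isolated)
13 | 4-(1,3-dioxolan-2-yl)-3-methoxy-N,N-dimethyl-2H-benzoxet-2-amine | CN(C)C1Oc2ccc(C3OCCO3)c(OC)c21 | intermediate (not isolated)
14 | 6-[(dimethylamino)methylidene]-4-(1,3-dioxolan-2-yl)-5-methoxycyclohexa-2,4-dien-1-one | O=C1C=CC(C2OCCO2)=C(OC)C1=CN(C)C | intermediate (not isolated)
15 | 2-[1-(dimethylamino)-2-(dimethylsulfonio)-3-ethoxy-3-oxopropyl]-4-(1,3-dioxolan-2-yl)-3-methoxyphenolate (relative configuration not defined) | CCOC(=O)C([S+](C)C)C(N(C)C)c1c([O-])ccc(C2OCCO2)c1OC | intermediate (not isolated)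
16 | ethyl 3-(dimethylamino)-5-(1,3-dioxolan-2-yl)-4-methoxy-2,3-dihydro-1-benzofuran-2-carboxylate (relative configuration not defined) | CCOC(=O)C1Oc2ccc(C3OCCO3)c(OC)c2C1N(C)C | intermediate (not isolated)
17 | ethyl 5-(1,3-dioxolan-2-yl)-4-methoxy-1-benzofuran-2-carboxylate | CCOC(=O)c1cc2c(OC)c(C3OCCO3)ccc2o1 | intermediate
18 | 1-[5-(1,3-dioxolan-2-yl)-4-methoxy-1-benzofuran-2-yl]ethan-1-one | CC(=O)c1cc2c(OC)c(C3OCCO3)ccc2o1 | intermediate (not isolated)
19 | 2-[5-(1,3-dioxolan-2-yl)-4-methoxy-1-benzofuran-2-yl]propan-2-ol | CC(C)(O)c1cc2c(OC)c(C3OCCO3)ccc2o1 | intermediate
20 | 2-[(2S)-5-(1,3-dioxolan-2-yl)-4-methoxy-2,3-dihydro-1-benzofuran-2-yl]propan-2-ol | COc1c(C2OCCO2)ccc2c1C[C@@H](C(C)(C)O)O2 | intermediate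
21 | (2S)-2-(2-hydroxypropan-2-yl)-4-methoxy-2,3-dihydro-1-benzofuran-5-carbaldehyde | COc1c(C=O)ccc2c1C[C@@H](C(C)(C)O)O2 | intermediate
22 | 1-(4-hydroxyphenyl)ethan-1-one (4-hydroxyacetophenone) | CC(=O)c1ccc(O)cc1 | starting material
23 | 3-hydroxy-3-[(2S)-2-(2-hydroxypropan-2-yl)-4-methoxy-2,3-dihydro-1-benzofuran-5-yl]-1-(4-hydroxyphenyl)propan-1-one (both epimers at the new carbinol carbon) | COc1c(C(O)CC(=O)c2ccc(O)cc2)ccc2c1C[C@@H](C(C)(C)O)O2 | intermediate (not isolated)
24 | (2E)-3-[(2S)-2-(2-hydroxypropan-2-yl)-4-methoxy-2,3-dihydro-1-benzofuran-5-yl]-1-(4-hydroxyphenyl)prop-2-en-1-one | COc1c(/C=C/C(=O)c2ccc(O)cc2)ccc2c1C[C@@H](C(C)(C)O)O2 | target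

## Step count and least certain steps

Total step count: 9. Longest linear sequence: 9 steps (1 to 24); 10, 11 and 22 enter as purchased materials.

**Step 5 (key step).** The likely failures are capture of the aryne by the ylide carbon or by liberated dimethylamine in competition with the formamide oxygen, hydrolysis of 14 by adventitious water, and some loss of regiocontrol because the C4 methoxy group is twisted by its C5 neighbour. The fallback separates the events using known chemistry and sets out from 9. The aryne is generated with CsF in 10 without the ylide and the mixture is quenched with water, which hydrolyses 14 to 3-(1,3-dioxolan-2-yl)-6-hydroxy-2-methoxybenzaldehyde F1. F1 is heated with ethyl bromoacetate and K2CO3 in DMF. O-Alkylation gives ethyl 2-[4-(1,3-dioxolan-2-yl)-2-formyl-3-methoxyphenoxy]acetate F2, which closes by intramolecular aldol addition to ethyl 5-(1,3-dioxolan-2-yl)-3-hydroxy-4-methoxy-2,3-dihydro-1-benzofuran-2-carboxylate F3 and dehydrates. The route is rejoined at 17.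

**Step 3.** Two processes may intervene: Lewis-acid opening of the dioxolane by the silyl triflate before N-silylation is complete, and lithiation ortho to the carbamate on its unhindered side instead of between the two oxygens. The fallback uses a carbamate that needs no silyl triflate and sets out from 1. Diethylcarbamoyl chloride and K2CO3 give 4-formyl-3-methoxyphenyl diethylcarbamate F4. Acetalisation as in step 2 gives 4-(1,3-dioxolan-2-yl)-3-methoxyphenyl diethylcarbamate F5. s-BuLi–TMEDA in THF at −78 °C followed by TMSCl gives 4-(1,3-dioxolan-2-yl)-3-methoxy-2-(trimethylsilyl)phenyl diethylcarbamate F6. Reductive cleavage of the carbamate with LiAlH4 in THF, which touches neither the acetal nor the aryl–silicon bond, returns to the route at 8. Compound 8 is then triflated with PhNTf2 and DBU as in the second stage of step 4 to give 9. The cost is one extra step.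

**Step 7.** The risk is low turnover or poor facial discrimination, because the C2 substituent is a fully substituted carbinol carbon, bulkier than the alkyl and aryl groups for which this catalyst class is established; partial reduction of the benzene ring at forcing pressure is a further risk. The fallback replaces asymmetric catalysis by conjugate reduction and resolution and sets out from 17. Mg in MeOH reduces the furan C2=C3 bond with ester exchange to give racemic methyl 5-(1,3-dioxolan-2-yl)-4-methoxy-2,3-dihydro-1-benzofuran-2-carboxylate F7. Preparative chromatography on a chiral stationary phase gives the (2S)-ester F8. The (2R)-ester F9 is racemised with NaOMe in MeOH and recycled. F8 is treated with MeMgBr in THF at −78 → 0 °C, adding to the ester faster than it enolises it, and the route is rejoined at 20.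

**Step 9.** The acetophenone is deprotonated first at the phenol, so enolate formation is slow. Prolonged exposure to concentrated hydroxide may lead to incomplete conversion or conjugate addition of alkoxide to the product. The fallback replaces the aldol condensation by an olefination and sets out from 21. 2-Bromo-1-(4-hydroxyphenyl)ethan-1-one and PPh3 give [2-(4-hydroxyphenyl)-2-oxoethyl]triphenylphosphonium bromide F10. Aqueous Na2CO3 converts it into the stabilised ylide 1-(4-hydroxyphenyl)-2-(triphenyl-λ5-phosphanylidene)ethan-1-one F11. A Wittig reaction of F11 with 21 in toluene at 100 °C under neutral conditions should give the E-enone directly, rejoining the route at 24.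

## Further compounds

F1 | step 5 | 3-(1,3-dioxolan-2-yl)-6-hydroxy-2-methoxybenzaldehyde | COc1c(C2OCCO2)ccc(O)c1C=O
F2 | step 5 | ethyl 2-[4-(1,3-dioxolan-2-yl)-2-formyl-3-methoxyphenoxy]acetate | CCOC(=O)COc1ccc(C2OCCO2)c(OC)c1C=O
F3 | step 5 | ethyl 5-(1,3-dioxolan-2-yl)-3-hydroxy-4-methoxy-2,3-dihydro-1-benzofuran-2-carboxylate | CCOC(=O)C1Oc2ccc(C3OCCO3)c(OC)c2C1O
F4 | step 3 | 4-formyl-3-methoxyphenyl diethylcarbamate | CCN(CC)C(=O)Oc1ccc(C=O)c(OC)c1
F5 | step 3 | 4-(1,3-dioxolan-2-yl)-3-methoxyphenyl diethylcarbamate | CCN(CC)C(=O)Oc1ccc(C2OCCO2)c(OC)c1
F6 | step 3 | 4-(1,3-dioxolan-2-yl)-3-methoxy-2-(trimethylsilyl)phenyl diethylcarbamate | CCN(CC)C(=O)Oc1ccc(C2OCCO2)c(OC)c1[Si](C)(C)C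
F7 | step 7 | racemic methyl 5-(1,3-dioxolan-2-yl)-4-methoxy-2,3-dihydro-1-benzofuran-2-carboxylate | COc1c(C2OCCO2)ccc2c1CC(C(=O)OC)O2
F8 | step 7 | methyl (2S)-5-(1,3-dioxolan-2-yl)-4-methoxy-2,3-dihydro-1-benzofuran-2-carboxylate | COc1c(C2OCCO2)ccc2c1C[C@@H](C(=O)OC)O2
F9 | step 7 | methyl (2R)-5-(1,3-dioxolan-2-yl)-4-methoxy-2,3-dihydro-1-benzofuran-2-carboxylate | COc1c(C2OCCO2)ccc2c1C[C@H](C(=O)OC)O2
F10 | step 9 | [2-(4-hydroxyphenyl)-2-oxoethyl]triphenylphosphonium bromide | [Br-].O=C(C[P+](c1ccccc1)(c1ccccc1)c1ccccc1)c1ccc(O)cc1
F11 | step 9 | 1-(4-hydroxyphenyl)-2-(triphenyl-λ5-phosphanylidene)ethan-1-one | O=C(C=P(c1ccccc1)(c1ccccc1)c1ccccc1)c1ccc(O)cc1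
A1 | alternative 1 | cyclohexane-1,3-dione | O=C1CCCC(=O)C1
A2 | alternative 1 | (2Z)-but-2-ene-1,4-diyl dimethyl biscarbonate | COC(=O)OC/C=C\COC(=O)OC
A3 | alternative 1 | (2S)-2-ethenyl-3,5,6,7-tetrahydro-1-benzofuran-4(2H)-one | O=C1CCCC2=C1C[C@@H](C=C)O2
A4 | alternative 1 | (2S)-2-ethenyl-2,3-dihydro-1-benzofuran-4-ol | Oc1cccc2c1C[C@@H](C=C)O2
A5 | alternative 2 | N'-[(E)-(3-bromo-2-methoxy-6-{2-methyl-2-[(triethylsilyl)oxy]propoxy}phenyl)methylidene]-4-methylbenzenesulfonohydrazide | COc1c(Br)ccc(OCC(C)(C)O[Si](CC)(CC)CC)c1/C=N/NS(=O)(=O)c1ccc(C)cc1
A6 | alternative 2 | (S)-{[2-(5-bromo-4-methoxy-2,3-dihydro-1-benzofuran-2-yl)propan-2-yl]oxy}triethylsilane | COc1c(Br)ccc2c1C[C@@H](C(C)(C)O[Si](CC)(CC)CC)O2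
A7 | alternative 3 | methyl 3-{[(3S)-2-hydroxy-6-methoxy-2-methylhex-5-yn-3-yl]oxy}-2-oxo-2H-pyran-6-carboxylate | COC#CC[C@@H](C(C)(C)O)Oc1ccc(C(=O)OC)oc1=O
A8 | alternative 3 | methyl (2S)-2-(2-hydroxypropan-2-yl)-4-methoxy-2,3-dihydro-1-benzofuran-5-carboxylate | COC(=O)c1ccc2c(c1OC)C[C@@H](C(C)(C)O)O2
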